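Saturday's run is this flask followed to 144 h, while Sunday's, cooler and with less substrate, ends at 40.0 h with product still rising, so I reckon from Saturday's.

| setting | Saturday's | Sunday's | flask |
|---|---|---|---|
| substrate | 0.80 M | 0.54 M | 0.80 M |
| coupling partner | 0.80 M | 0.80 M | 0.800 M |
| temperature | 80 °C | 75 °C | 80 °C |
| remark | the very flask that is asked about, followed so far | run made earlier |  |
| time |  |  | 8.0 d |

| run | time / h | product / % | substrate / % |
|---|---|---|---|
| Saturday's | 30.0 | 27 | 71 |
| Saturday's | 60.0 | 37 | 62 |
| Saturday's | 96.0 | 41 | 56 |
| Saturday's | 120 | 41 | 57 |
| Saturday's | 144 | 41 | 57 |
| Sunday's | 3.00 | 0 | 100 |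
| Sunday's | 5.00 | 2 | 97 |
| Sunday's | 10.0 | 3 | 89 |
| Sunday's | 20.0 | 11 | 83 |
| Sunday's | 40.0 | 21 | 74 |

(scatter of a reading: 2 percentage points)

- product, in percent of the substrate first charged, at 8.0 d
- the option that brings most further product ("none" if no option brings more than 2 percentage points) (green / ochre / violet / amber / none)
- product present, with what was taken out counted in, in percent of the substrate first charged, after green
- product present, with what was taken out counted in, in percent of the substrate first charged, after ochre

- green: at 8.0 d add coupling partner, 50.0% of the amount charged, then wait 2.5 d
- ochre: at 8.0 d raise the temperature by 10 K, then wait 2.5 d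
- violet: at 8.0 d take out 90% of the product then present, then wait 2.5 d
- amber: change nothing and wait 2.5 d more

- what is taken out of product is counted as made
- additions bring no volume worth counting

Two of Saturday's numbers don't seem to go together: the readings of the flask hold at 41% product from 96.0 h on, yet with equal charges and one coupling partner per product, 59.0% of the coupling partner ought to be there beside 57% substrate. Read as second order, with k the rate constant of substrate and coupling partner going to product, the first reading gives k = 0.0154 M⁻¹ h⁻¹, and that k at these amounts predicts 19 percentage points more product between 96.0 h and 144 h, where the readings show 0 points.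

So either the back reaction balances the forward one, or the coupling partner is being lost by another path and the amount I assumed isn't there. As I read it, Saturday's product curve doesn't separate these, but green should pay under both, and violet under the first and not the second, so I commit to green and size it by the second.

If coupling partner is lost on its own clock, the logarithm of substrate's fall follows the time-integral of coupling partner, which I take, as an approximation at this substrate charge and temperature, to scale with its charge. I therefore carry R = 0.703 M⁻¹, the reach: the natural logarithm of charged over stalled substrate, per molar of coupling partner charged.

Green adds 0.400 M, which R turns into 14 points of further product. The gap to the plateau at the first reading gives a stall time of 27.9 h, so within 2.5 d about 12 points arrives, and I expect 53.0% after green, with about 41% now and after ochre.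

The forecast gives 41% now, 52% after green and 40.5% after ochre, and names violet, saying “removal, then re-equilibration, counts about 55%”.

The flask gives 42.0% at 8.0 d, and the best option is green, at 54.0%, with 38.2% after ochre.

    substrate + coupling partner ⇌ intermediate (K = 0.550 M⁻¹, k = 7.60 × 10⁻⁶ M⁻¹ s⁻¹, Ea = 104 kJ mol⁻¹, ΔH = −21.0 kJ mol⁻¹)
    intermediate ⇌ product + by-product (K = 28.0 M, k = 5.50 × 10⁻⁵ s⁻¹, Ea = 114 kJ mol⁻¹, ΔH = −57.0 kJ mol⁻¹)
    coupling partner → decomposed reagent (k = 4.50 × 10⁻⁶ s⁻¹, Ea = 114 kJ mol⁻¹)
    (constants at 80 °C)

At 192 h the coupling partner in the flask, the limiting reagent, stands at 1.30% of its charge, less than the substrate's 57.5%. By R that remnant is worth 0.42 points, less than the 2 points that counts as a gain, while amber changes the product by −0.54 points. For the neighbour flask charged with 0.48 M of coupling partner, R gives 71.4% of substrate left, and that neighbour ends at 72.3%.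

All runs are simulated with made-up constants; noise was put on by code.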